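**Retrosynthetic overview**

1. The target is the dibenzylbutane guaiacyl–C7H2–C8H(C9H3)–C8'H(C9'H2OAc)–C7'H2–syringyl, (8S,8'R). The route rests on one feature: C7 is a benzylic CH2 para to the guaiacyl OH. It can therefore be carried as the benzylic C–O stereocentre (C5) of a γ-lactone (oxolan-2-one ring) whose carbonyl carbon is C9', and be erased at the end by hydrogenolysis.
2. Disconnections, backwards: C7–O and the two O-benzyl groups (one hydrogenolysis); the C9' acetate and C9' oxidation level (acetylation, LiAlH4); the C7'–aryl bond (rhodium-catalysed 1,4-addition of a syringylboronic acid to the exo-methylene lactone, C8' then equilibrated trans to the C8 methyl); the C7–C8 and O–C9' bonds (acid-catalysed crotylboration–lactonisation of O-benzylvanillin with a 2-ethoxycarbonyl crotylboronate).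
3. Ring order: the oxolan-2-one is the only ring built. It is closed in the key step, serves as the template for C8', and is opened by reduction before C7–O is cleaved.

Key step: step 2

Assumption: the (R)-configured phosphoric acid is taken to direct the crotyl carbon to the re face of the aldehyde, as it does with ester-free allyl- and crotylboronates; if the opposite sense were found on 7, the (S)-acid would be used.

**Step 1**
Reactants: 1 ethyl but-2-ynoate; 2 2-(iodomethyl)-4,4,5,5-tetramethyl-1,3,2-dioxaborolane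
Product: 4 ethyl (Z)-2-[(4,4,5,5-tetramethyl-1,3,2-dioxaborolan-2-yl)methyl]but-2-enoate, via alkenylalane 3 (not isolated)
Conditions: i-Bu2AlH, HMPA, THF, 0 °C; then 2, 0 °C → rt
Reagents that add atoms: none
Why: syn-hydroalumination of the ynoate by the i-Bu2AlH–HMPA complex places aluminium on C2 and hydrogen on C3 on the same side, and the alkenylalane is alkylated at carbon by the iodomethylboronate with retention (Matteson-type borate formation and 1,2-shift), so the methyl group ends trans to CH2B; this is a known preparation of 2-alkoxycarbonyl allylboronates.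

**Step 2**
Reactants: 5 4-benzyloxy-3-methoxybenzaldehyde (commercial); 4 ethyl (Z)-2-[(4,4,5,5-tetramethyl-1,3,2-dioxaborolan-2-yl)methyl]but-2-enoate
Product: 7 (4R,5R)-5-(4-benzyloxy-3-methoxyphenyl)-4-methyl-3-methylideneoxolan-2-one, via O-boryl hydroxy ester 6 (not isolated)
Conditions: (R)-3,3'-bis(2,4,6-triisopropylphenyl)-1,1'-binaphthyl-2,2'-diyl hydrogen phosphate [(R)-TRIP] (10 mol %), 4 Å MS, PhMe, rt; then 50 °C
Reagents that add atoms: none
Why: Proposed new method: the phosphoric acid is expected to hydrogen-bond through P–OH to a boronate oxygen of 4 and through P=O to the formyl C–H of 5, lowering the barrier of a closed six-membered chair (Zimmerman–Traxler-type) allyl transfer that joins the aldehyde carbon (C7) to the crotyl γ-carbon (C8) and gives borate 6; the closest known reaction types are the chiral phosphoric acid-catalysed allyl- and crotylboration of aldehydes with ester-free pinacol boronates and the thermal or Lewis acid-promoted allylboration–lactonisation of 2-alkoxycarbonyl allylboronates, which have not been combined. The oxolan-2-one ring then closes by 5-exo-trig acyl substitution, the boron-bound oxygen attacking the ethyl ester and passing ethoxide to boron. C5 is set by the catalyst, which exposes the re face of the aldehyde; C4 is set relative to C5 by the alkene geometry of 4, because the methyl group trans to CH2B sits equatorial in the chair and so leads to the anti adduct and the trans lactone. The step needs enantiofacial control and anti selectivity: the first rests on the absence of an uncatalysed background reaction of this electron-poor boronate at or below room temperature, the second on the geometric purity of 4. Later ionisation at the electron-rich benzylic C5 would not endanger the route, since C4 is untouched and the trans lactone is the thermodynamic one.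

**Step 3**
Reactants: 8 4-bromo-2,6-dimethoxyphenol
Product: 9 2-benzyloxy-5-bromo-1,3-dimethoxybenzene
Conditions: BnBr, K2CO3, DMF, 60 °C
Reagents that add atoms: benzyl bromide, BrCc1ccccc1
Why: Williamson ether synthesis on the phenoxide, which masks the syringyl OH as a benzyl ether that falls off in the final hydrogenolysis.

**Step 4**
Reactants: 9 2-benzyloxy-5-bromo-1,3-dimethoxybenzene
Product: 12 (4-benzyloxy-3,5-dimethoxyphenyl)boronic acid, via aryllithium 10 (not isolated), via lithium aryltriisopropoxyborate 11 (not isolated)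
Conditions: n-BuLi, THF, −78 °C; B(Oi-Pr)3, −78 °C → rt; 1 M HCl
Reagents that add atoms: triisopropyl borate, CC(C)OB(OC(C)C)OC(C)C; water, O
Why: bromine–lithium exchange is fast at −78 °C, and the aryllithium is trapped by the borate ester and hydrolysed to the boronic acid (standard lithiation–borylation).

**Step 5**
Reactants: 7 (4R,5R)-5-(4-benzyloxy-3-methoxyphenyl)-4-methyl-3-methylideneoxolan-2-one; 12 (4-benzyloxy-3,5-dimethoxyphenyl)boronic acid
Product: 13 (4R,5R)-3-[(4-benzyloxy-3,5-dimethoxyphenyl)methyl]-5-(4-benzyloxy-3-methoxyphenyl)-4-methyloxolan-2-one as a mixture of C3 epimers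
Conditions: [Rh(cod)OH]2 (3 mol %), dioxane/H2O (10:1), 50 °C
Reagents that add atoms: none
Why: Hayashi–Miyaura 1,4-addition, in which transmetalation gives an aryl–rhodium species (monovalent rhodium) that adds across the unhindered exo-methylene and the rhodium enolate is protonated by water; C3 is formed without control and is corrected in step 6.

**Step 6**
Reactants: 13 (4R,5R)-3-[(4-benzyloxy-3,5-dimethoxyphenyl)methyl]-5-(4-benzyloxy-3-methoxyphenyl)-4-methyloxolan-2-one (C3 epimers)
Product: 14 (3R,4R,5R)-3-[(4-benzyloxy-3,5-dimethoxyphenyl)methyl]-5-(4-benzyloxy-3-methoxyphenyl)-4-methyloxolan-2-one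
Conditions: DBU (0.5 equiv), PhMe, 40 °C
Reagents that add atoms: none
Why: reversible enolisation at C3, the only acidic C–H, should funnel the mixture to the all-trans lactone in which the benzyl group is trans to the C4 methyl (thermodynamic base epimerisation of an α-substituted γ-butyrolactone); this sets C8' as R.

**Step 7**
Reactants: 14 (3R,4R,5R)-3-[(4-benzyloxy-3,5-dimethoxyphenyl)methyl]-5-(4-benzyloxy-3-methoxyphenyl)-4-methyloxolan-2-one
Product: 15 (1R,2R,3R)-3-[(4-benzyloxy-3,5-dimethoxyphenyl)methyl]-1-(4-benzyloxy-3-methoxyphenyl)-2-methylbutane-1,4-diol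
Conditions: LiAlH4, THF, 0 °C → rt
Reagents that add atoms: none
Why: hydride reduction of the lactone to the 1,4-diol turns the carbonyl carbon into C9'H2OH, leaves the aryl benzyl ethers alone and touches no stereocentre.

**Step 8**
Reactants: 15 (1R,2R,3R)-3-[(4-benzyloxy-3,5-dimethoxyphenyl)methyl]-1-(4-benzyloxy-3-methoxyphenyl)-2-methylbutane-1,4-diol
Product: 16 (1R,2R,3R)-3-[(4-benzyloxy-3,5-dimethoxyphenyl)methyl]-1-(4-benzyloxy-3-methoxyphenyl)-2-methylbutane-1,4-diyl diacetate
Conditions: Ac2O, pyridine, DMAP (cat.), CH2Cl2, rt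
Reagents that add atoms: acetic anhydride, CC(=O)OC(C)=O
Why: DMAP-catalysed acylation of both hydroxyls installs the C9' acetate while both phenols are still masked, and turns the C7 hydroxyl into a better leaving group for hydrogenolysis.

**Step 9**
Reactants: 16 (1R,2R,3R)-3-[(4-benzyloxy-3,5-dimethoxyphenyl)methyl]-1-(4-benzyloxy-3-methoxyphenyl)-2-methylbutane-1,4-diyl diacetate
Product: 17 [(2R,3S)-2-[(4-hydroxy-3,5-dimethoxyphenyl)methyl]-4-(4-hydroxy-3-methoxyphenyl)-3-methylbutyl] acetate (target)
Conditions: H2 (1 atm), 10% Pd/C, EtOAc, rt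
Reagents that add atoms: none
Why: palladium-catalysed hydrogenolysis should cleave the two aryl benzyl ethers and the C7–OAc bond, which is benzylic and para-oxygenated, while the primary acetate is not benzylic and stays; no stereocentre is formed, and C8 changes descriptor from R to S only because C7 loses its oxygen.

**Compound list**

1 | ethyl but-2-ynoate | CC#CC(=O)OCC | starting material
2 | 2-(iodomethyl)-4,4,5,5-tetramethyl-1,3,2-dioxaborolane | ICB1OC(C)(C)C(C)(C)O1 | starting material
3 | ethyl (E)-2-[bis(2-methylpropyl)alumanyl]but-2-enoate | C/C=C(/[Al](CC(C)C)CC(C)C)C(=O)OCC | intermediate (not isolated)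
4 | ethyl (Z)-2-[(4,4,5,5-tetramethyl-1,3,2-dioxaborolan-2-yl)methyl]but-2-enoate | C/C=C(/CB1OC(C)(C)C(C)(C)O1)C(=O)OCC | intermediate
5 | 4-benzyloxy-3-methoxybenzaldehyde | COc1cc(C=O)ccc1OCc1ccccc1 | starting material
6 | ethyl (3R,4R)-4-(4-benzyloxy-3-methoxyphenyl)-3-methyl-2-methylidene-4-[(4,4,5,5-tetramethyl-1,3,2-dioxaborolan-2-yl)oxy]butanoate | C=C(C(=O)OCC)[C@@H](C)[C@@H](OB1OC(C)(C)C(C)(C)O1)c1ccc(OCc2ccccc2)c(OC)c1 | intermediate (not isolated)
7 | (4R,5R)-5-(4-benzyloxy-3-methoxyphenyl)-4-methyl-3-methylideneoxolan-2-one | C=C1C(=O)O[C@@H](c2ccc(OCc3ccccc3)c(OC)c2)[C@@H]1C | intermediate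
8 | 4-bromo-2,6-dimethoxyphenol | COc1cc(Br)cc(OC)c1O | starting material
9 | 2-benzyloxy-5-bromo-1,3-dimethoxybenzene | COc1cc(Br)cc(OC)c1OCc1ccccc1 | intermediate
10 | (4-benzyloxy-3,5-dimethoxyphenyl)lithium | COc1cc([Li])cc(OC)c1OCc1ccccc1 | intermediate (not isolated)
11 | lithium (4-benzyloxy-3,5-dimethoxyphenyl)tri(propan-2-yloxy)borate | [Li+].COc1cc([B-](OC(C)C)(OC(C)C)OC(C)C)cc(OC)c1OCc1ccccc1 | intermediate (not isolated)
12 | (4-benzyloxy-3,5-dimethoxyphenyl)boronic acid | COc1cc(B(O)O)cc(OC)c1OCc1ccccc1 | intermediate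
13 | (4R,5R)-3-[(4-benzyloxy-3,5-dimethoxyphenyl)methyl]-5-(4-benzyloxy-3-methoxyphenyl)-4-methyloxolan-2-one, C3 epimer mixture | COc1cc(CC2C(=O)O[C@@H](c3ccc(OCc4ccccc4)c(OC)c3)[C@@H]2C)cc(OC)c1OCc1ccccc1 | intermediate
14 | (3R,4R,5R)-3-[(4-benzyloxy-3,5-dimethoxyphenyl)methyl]-5-(4-benzyloxy-3-methoxyphenyl)-4-methyloxolan-2-one | COc1cc(C[C@H]2C(=O)O[C@@H](c3ccc(OCc4ccccc4)c(OC)c3)[C@@H]2C)cc(OC)c1OCc1ccccc1 | intermediate
15 | (1R,2R,3R)-3-[(4-benzyloxy-3,5-dimethoxyphenyl)methyl]-1-(4-benzyloxy-3-methoxyphenyl)-2-methylbutane-1,4-diol | COc1cc(C[C@@H](CO)[C@@H](C)[C@@H](O)c2ccc(OCc3ccccc3)c(OC)c2)cc(OC)c1OCc1ccccc1 | intermediate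
16 | (1R,2R,3R)-3-[(4-benzyloxy-3,5-dimethoxyphenyl)methyl]-1-(4-benzyloxy-3-methoxyphenyl)-2-methylbutane-1,4-diyl diacetate | COc1cc(C[C@@H](COC(C)=O)[C@@H](C)[C@@H](OC(C)=O)c2ccc(OCc3ccccc3)c(OC)c2)cc(OC)c1OCc1ccccc1 | intermediate
17 | [(2R,3S)-2-[(4-hydroxy-3,5-dimethoxyphenyl)methyl]-4-(4-hydroxy-3-methoxyphenyl)-3-methylbutyl] acetate | COc1cc(C[C@H](C)[C@H](COC(C)=O)Cc2cc(OC)c(O)c(OC)c2)ccc1O | target

**Step count**

Total steps: 9. Longest linear sequence: 7 (steps 1, 2, 5, 6, 7, 8, 9; the aryl branch through steps 3 and 4 is equally long).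

**Steps most likely to fail**

Step 2 (Proposed new method). The weak acid may fail to activate the electron-poor, ester-bearing boronate, so that there is no turnover. The ester group may also disturb the hydrogen-bonded chair, which would give poor facial selectivity. The fallback keeps the known acid-catalysed crotylboration and adds the carbonyl carbon afterwards; it sets out from 5 and returns to the route at 7.
- Aldehyde 5 is crotylated with commercial (E)-crotylboronic acid pinacol ester and the same (R)-acid (5 mol %) in PhMe at −30 °C, a known reaction, to give the anti alcohol (1R,2R)-1-(4-benzyloxy-3-methoxyphenyl)-2-methylbut-3-en-1-ol F1.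
- Hydroboration with 9-BBN followed by NaOH/H2O2 should give (1R,2R)-1-(4-benzyloxy-3-methoxyphenyl)-2-methylbutane-1,4-diol F2.
- PhI(OAc)2 with catalytic TEMPO oxidises the primary alcohol and then the lactol to (4R,5R)-5-(4-benzyloxy-3-methoxyphenyl)-4-methyloxolan-2-one F3.
- LiN(i-Pr)2 and then Eschenmoser's salt give the Mannich base (4R,5R)-5-(4-benzyloxy-3-methoxyphenyl)-3-[(dimethylamino)methyl]-4-methyloxolan-2-one F4.
- Quaternisation with MeI and elimination with NaHCO3 should deliver 7.

Step 5. The exocyclic double bond may migrate into the ring to an unreactive butenolide, β-hydride elimination may take the place of protonation, or the electron-rich boronic acid may protodeboronate before transmetalation. The fallback replaces the rhodium–boron chemistry by organocopper conjugate addition; it sets out from 9 (with 7) and returns at 13.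
- Bromide 9 is converted with Mg in THF into (4-benzyloxy-3,5-dimethoxyphenyl)magnesium bromide F5.
- F5 is added to 7 with CuBr·SMe2 (20 mol %) in THF at −40 °C, a known copper-catalysed 1,4-addition of Grignard reagents to α-methylene lactones.
- Quenching with aqueous NH4Cl should give 13, which enters step 6 unchanged.

Step 9. Cleavage of the hindered secondary benzylic C–O bond may be slow. After O-debenzylation the free para-phenol can then expel acetate to a quinone methide, which can tautomerise with loss of the C8 configuration or be attacked by the syringyl ring. The fallback removes the C7 oxygen through a benzylic radical and not a cation; it sets out from 15 and returns at 17.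
- Diol 15 is acetylated at the primary hydroxyl only (Candida antarctica lipase B, vinyl acetate, MTBE) to give [(2R,3R,4R)-2-[(4-benzyloxy-3,5-dimethoxyphenyl)methyl]-4-(4-benzyloxy-3-methoxyphenyl)-4-hydroxy-3-methylbutyl] acetate F6.
- 1,1'-Thiocarbonyldiimidazole and DMAP in CH2Cl2 convert the benzylic alcohol into [(2R,3R,4R)-2-[(4-benzyloxy-3,5-dimethoxyphenyl)methyl]-4-(4-benzyloxy-3-methoxyphenyl)-4-(imidazole-1-carbothioyloxy)-3-methylbutyl] acetate F7.
- Bu3SnH and AIBN in PhMe at 80 °C (Barton–McCombie deoxygenation) should give [(2R,3S)-2-[(4-benzyloxy-3,5-dimethoxyphenyl)methyl]-4-(4-benzyloxy-3-methoxyphenyl)-3-methylbutyl] acetate F8.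
- H2 over 10% Pd/C in EtOAc then has only the two aryl benzyl ethers to cleave and should give 17.

**Further compounds**

F1 | step 2 | (1R,2R)-1-(4-benzyloxy-3-methoxyphenyl)-2-methylbut-3-en-1-ol | C=C[C@@H](C)[C@@H](O)c1ccc(OCc2ccccc2)c(OC)c1
F2 | step 2 | (1R,2R)-1-(4-benzyloxy-3-methoxyphenyl)-2-methylbutane-1,4-diol | OCC[C@@H](C)[C@@H](O)c1ccc(OCc2ccccc2)c(OC)c1
F3 | step 2 | (4R,5R)-5-(4-benzyloxy-3-methoxyphenyl)-4-methyloxolan-2-one | O=C1C[C@@H](C)[C@H](c2ccc(OCc3ccccc3)c(OC)c2)O1
F4 | step 2 | (4R,5R)-5-(4-benzyloxy-3-methoxyphenyl)-3-[(dimethylamino)methyl]-4-methyloxolan-2-one, C3 epimer mixture | CN(C)CC1C(=O)O[C@@H](c2ccc(OCc3ccccc3)c(OC)c2)[C@@H]1C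
F5 | step 5 | (4-benzyloxy-3,5-dimethoxyphenyl)magnesium bromide | COc1cc([Mg]Br)cc(OC)c1OCc1ccccc1
F6 | step 9 | [(2R,3R,4R)-2-[(4-benzyloxy-3,5-dimethoxyphenyl)methyl]-4-(4-benzyloxy-3-methoxyphenyl)-4-hydroxy-3-methylbutyl] acetate | COc1cc(C[C@@H](COC(C)=O)[C@@H](C)[C@@H](O)c2ccc(OCc3ccccc3)c(OC)c2)cc(OC)c1OCc1ccccc1
F7 | step 9 | [(2R,3R,4R)-2-[(4-benzyloxy-3,5-dimethoxyphenyl)methyl]-4-(4-benzyloxy-3-methoxyphenyl)-4-(imidazole-1-carbothioyloxy)-3-methylbutyl] acetate | COc1cc(C[C@@H](COC(C)=O)[C@@H](C)[C@@H](OC(=S)n5ccnc5)c2ccc(OCc3ccccc3)c(OC)c2)cc(OC)c1OCc1ccccc1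
F8 | step 9 | [(2R,3S)-2-[(4-benzyloxy-3,5-dimethoxyphenyl)methyl]-4-(4-benzyloxy-3-methoxyphenyl)-3-methylbutyl] acetate | COc1cc(C[C@@H](COC(C)=O)[C@@H](C)Cc2ccc(OCc3ccccc3)c(OC)c2)cc(OC)c1OCc1ccccc1
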